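Fragransin B1 is meso: a mirror plane through O1 and the midpoint of C3–C4 of the oxolane ring relates C2 to C5 and the two syringyl rings. The route therefore rests on disconnecting both aryl–C(benzylic) bonds to 2,6-dimethoxyphenol and a meso C6 bis-acetal, 2,5-dimethoxy-cis-3,4-dimethyloxolane, made from meso-2,3-dimethylsuccinic acid. In one protecting-group-free operation a twofold Friedel–Crafts arylation installs both rings. Its second C–C bond formation joins the free phenol to the in situ-formed 2-aryl-5-methoxyoxolane through a cyclic oxocarbenium ion and sets the last stereocentre trans to the adjacent methyl, restoring the mirror plane.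

Key step: step 3

Remark: the target, (2S,3S,4R,5R) with two identical aryl groups, is an achiral meso compound (aryl groups cis to each other, each trans to its neighbouring methyl, methyls cis), so only relative configuration is controlled; chiral intermediates are racemic and drawn as one enantiomer.

Step 1
Reactants: 1 meso-2,3-dimethylsuccinic acid
Product: 2 meso-2,3-dimethylbutane-1,4-diol
Conditions: LiAlH4, THF, 0 °C to reflux; aqueous work-up
Reagents that add atoms: none
Why: LiAlH4 reduction of the dicarboxylic acid to the 1,4-diol; the α-carbons are not enolised at the carboxylate/aluminate stage, so the meso (erythro) relationship of the two methyl groups should be carried over unchanged.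

Step 2
Reactants: 2 meso-2,3-dimethylbutane-1,4-diol
Product: 4 2,5-dimethoxy-cis-3,4-dimethyloxolane, via meso-2,3-dimethylbutanedial 3 (not isolated)
Conditions: (COCl)2, DMSO, CH2Cl2, −78 °C; i-Pr2NEt, −78 to −30 °C; then HCl/MeOH (excess over amine), −30 °C to rt
Reagents that add atoms: methanol, CO
Why: Swern oxidation activates both primary hydroxyl groups as alkoxysulfonium ions before base is added, so the dialdehyde should form without a lactol that could be over-oxidised, and acid-catalysed methanolysis then closes the 1,4-dialdehyde to the cyclic bis-acetal in the way succinaldehyde gives 2,5-dimethoxytetrahydrofuran; the cis-dimethyl relationship comes from the meso diol, the hindered base and cold acidic quench guard the α-centres, and the anomeric mixture is irrelevant because both acetal carbons are ionised in step 3.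

Step 3
Reactants: 4 2,5-dimethoxy-cis-3,4-dimethyloxolane; 5 2,6-dimethoxyphenol (2.2 equiv)
Product: 7 fragransin B1, via mono-aryl acetal 6 (not isolated)
Conditions: BF3·OEt2 (2.5 equiv), CH2Cl2, −78 to −30 °C; Et3N then aq. NaHCO3 at −30 °C
Reagents that add atoms: none
Why: BF3 ionises one anomeric methoxy group of 4 to a cyclic oxocarbenium ion, C4 of phenol 5 (para to the free OH) adds to it to give 6, and the same ionisation–addition at the remaining acetal carbon with a second molecule of 5 forms the aryl–C bond that unites the C8 phenol with the C15 aryl-oxolane and completes the skeleton. The closest known reaction type is the Friedel–Crafts C-arylation of 2-alkoxyoxolanes (lactol ethers) by electron-rich arenes via five-membered oxocarbenium ions, run here twice on a meso bis-acetal. No ring is closed: the oxolane ring of 4 is carried through intact and only its two exocyclic C–O bonds are exchanged for C–aryl bonds. Each new benzylic stereocentre (C2 and C5) is controlled by the ring methyl groups: in the envelope oxocarbenium ion the arene should add to the face opposite the adjacent methyl (inside attack on the conformer with the C3/C4 methyls on the far face), which places each aryl trans to its neighbouring methyl and the two aryls cis. This is also the most stable arrangement for a 3,4-cis-dimethyl ring, so any reversible benzylic C–O ionisation should converge on the same isomer, and because the first arylation only breaks the mirror plane that the second restores, racemic 6 gives the meso product without absolute stereocontrol. The step needs para-regioselective C-arylation of the phenol and survival of the acid-labile p-hydroxybenzylic ether bonds; the free OH flanked by two methoxy groups leaves C4 as the only activated open position and makes O-aryl acetal formation reversible, while low temperature and only a slight excess of 5 should suppress over-arylation.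

Compound list
1 | meso-2,3-dimethylsuccinic acid, (2R,3S)-2,3-dimethylbutanedioic acid | C[C@@H](C(=O)O)[C@H](C)C(=O)O | starting material
2 | meso-2,3-dimethylbutane-1,4-diol | C[C@@H](CO)[C@H](C)CO | intermediate
3 | meso-2,3-dimethylbutanedial | C[C@@H](C=O)[C@H](C)C=O | intermediate
4 | 2,5-dimethoxy-cis-3,4-dimethyloxolane (meso dimethyl backbone, mixture of anomers) | COC1OC(OC)[C@H](C)[C@@H]1C | intermediate
5 | 2,6-dimethoxyphenol | COc1cccc(OC)c1O | starting material
6 | 4-[(2S*,3S*,4R*)-5-methoxy-3,4-dimethyloxolan-2-yl]-2,6-dimethoxyphenol (mono-aryl acetal; racemic, aryl trans to the C3 methyl, methyls cis, C5 anomers) | COc1cc([C@H]2OC(OC)[C@H](C)[C@@H]2C)cc(OC)c1O | intermediate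
7 | fragransin B1, 4,4'-[(2S,3S,4R,5R)-3,4-dimethyloxolane-2,5-diyl]bis(2,6-dimethoxyphenol) | COc1cc([C@H]2O[C@@H](c3cc(OC)c(O)c(OC)c3)[C@H](C)[C@@H]2C)cc(OC)c1O | target

Total steps: 3. Longest linear sequence: 3 steps (1 → 2 → 4 → 7).

Steps most likely to fail

Step 3 (key step). What may go wrong: under BF3 the p-hydroxybenzylic C–O bonds of 6 and of the product ionise to quinone-methide-like cations that are arylated a second time at the benzylic carbon or cyclise onto the resident ring; the oxocarbenium ions lose a proton to enol ethers and scramble the cis-dimethyl relationship; the two arylations cannot be steered separately. Fallback (sets out from 1, comes back at 7): the two aryl–carbon bonds are made by different, known reactions with the first phenol masked. Acid 1 is dehydrated (AcCl, reflux) to cis-2,3-dimethylsuccinic anhydride F1. Commercial 4-bromo-2,6-dimethoxyphenol is benzylated (BnBr, K2CO3, DMF) to 2-(benzyloxy)-5-bromo-1,3-dimethoxybenzene F2, and bromine–lithium exchange (n-BuLi, THF, −78 °C) gives [4-(benzyloxy)-3,5-dimethoxyphenyl]lithium F3, which is added to F1 at −78 °C to open it to racemic (2R*,3S*)-4-[4-(benzyloxy)-3,5-dimethoxyphenyl]-2,3-dimethyl-4-oxobutanoic acid F4. Felkin–Anh-controlled reduction of the aryl ketone with LiBH(s-Bu)3 (THF, −78 °C) and acidic work-up should close the 3,4-cis-4,5-trans-5-[4-(benzyloxy)-3,5-dimethoxyphenyl]-3,4-dimethyloxolan-2-one F5; i-Bu2AlH (CH2Cl2, −78 °C) gives the corresponding lactol F6; one Friedel–Crafts arylation of F6 with 5 (BF3·OEt2, CH2Cl2, −78 to −30 °C), anti to the C3 methyl, gives fragransin B1 mono-benzyl ether F7, whose benzyloxy ring resists benzylic ionisation better than a free phenol; hydrogenolysis (H2, Pd/C, EtOAc) then gives 7.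

Step 2. What may go wrong: epimerisation of the aldehyde α-carbons by the amine base during the Swern elimination (erosion of the cis-dimethyl relationship), loss of the small hydrate-forming dialdehyde, or over-methanolysis to the open-chain tetramethyl acetal. Fallback (sets out from 1, comes back at 4): no oxidation and no amine base in contact with the aldehyde. Acid 1 is coupled with MeNHOMe·HCl (EDC·HCl, HOBt, N-methylmorpholine, CH2Cl2) to meso-N,N'-dimethoxy-N,N',2,3-tetramethylbutanediamide F8; LiAlH4 (THF, −78 to 0 °C) reduces both amide groups only to the aldehyde level, and quenching into cold HCl/MeOH releases 3 under acid and converts it at once into 4.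

Step 1. What may go wrong: incomplete reduction of the poorly soluble dicarboxylate (hydroxy acid or lactone left behind) and retention of the small, water-soluble diol in the aluminium hydroxide cake. Fallback (sets out from 1, comes back at 2): Fischer esterification (MeOH, cat. H2SO4, reflux) gives dimethyl meso-2,3-dimethylsuccinate F9, a soluble, distillable substrate that is reduced with LiBH4 (THF, 0 °C to rt) and worked up without water (MeOH quench, evaporation of B(OMe)3) to give 2.

Further compounds
F1 | step 3 | cis-2,3-dimethylsuccinic anhydride (meso) | C[C@H]1C(=O)OC(=O)[C@H]1C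
F2 | step 3 | 2-(benzyloxy)-5-bromo-1,3-dimethoxybenzene | COc1cc(Br)cc(OC)c1OCc1ccccc1
F3 | step 3 | [4-(benzyloxy)-3,5-dimethoxyphenyl]lithium | [Li]c1cc(OC)c(OCc2ccccc2)c(OC)c1
F4 | step 3 | (2R*,3S*)-4-[4-(benzyloxy)-3,5-dimethoxyphenyl]-2,3-dimethyl-4-oxobutanoic acid (racemic) | COc1cc(C(=O)[C@H](C)[C@@H](C(=O)O)C)cc(OC)c1OCc1ccccc1
F5 | step 3 | 3,4-cis-4,5-trans-5-[4-(benzyloxy)-3,5-dimethoxyphenyl]-3,4-dimethyloxolan-2-one (racemic) | O=C1O[C@@H](c2cc(OC)c(OCc3ccccc3)c(OC)c2)[C@H](C)[C@@H]1C
F6 | step 3 | 3,4-cis-4,5-trans-5-[4-(benzyloxy)-3,5-dimethoxyphenyl]-3,4-dimethyloxolan-2-ol (lactol, racemic, anomers) | OC1O[C@@H](c2cc(OC)c(OCc3ccccc3)c(OC)c2)[C@H](C)[C@@H]1C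
F7 | step 3 | fragransin B1 mono-benzyl ether (racemic) | COc1cc([C@H]2O[C@@H](c3cc(OC)c(OCc4ccccc4)c(OC)c3)[C@H](C)[C@@H]2C)cc(OC)c1O
F8 | step 2 | meso-N,N'-dimethoxy-N,N',2,3-tetramethylbutanediamide | C[C@@H](C(=O)N(C)OC)[C@H](C)C(=O)N(C)OC
F9 | step 1 | dimethyl meso-2,3-dimethylsuccinate | C[C@@H](C(=O)OC)[C@H](C)C(=O)OC
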